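| flask | starting material | protic impurity | free enzyme | temperature | remark | time |
|---|---|---|---|---|---|---|
| south-west | 0.050 M | 0.034 M | 2 µM | −10 °C | run made earlier |  |
| south | 0.050 M | 0.075 M | 2 µM | 23 °C | run made earlier |  |
| north | 0.10 M | 0.050 M | 2 µM | −10 °C | run made earlier |  |
| Saturday's | 0.050 M | 0.0500 M | 2.0 µM | 5 °C |  | 30 h |
| Monday's | 0.050 M | 0.0500 M | 2.0 µM |  | at −25 °C until 10 h, from then on at 35 °C | 30 h |
| Thursday's | 0.050 M | 0.0500 M | 2.0 µM | −25 °C |  | 30 h |
| Sunday's | 0.050 M | 0.0500 M | 2.0 µM | 35 °C |  | 30 h |

- south-west (time / h: product / %, starting material / %): 3.00: 3.5, 94.9; 10.0: 11.1, 87.7; 15.0: 20.0, 82.0; 25.0: 35.4, 65.4; 40.0: 63.0, 33.7; 48.0: 84.1, 14.4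
- south (time / h: product / %, starting material / %): 1.50: 12.0, 77.1; 3.00: 22.6, 58.7; 5.00: 48.9, 28.7; 6.00: 58.7, 14.4; 8.00: 74.3, 1.7; 10.0: 73.7, 0
- north (time / h: product / %, starting material / %): 4.00: 0.2, 98.1; 8.00: 0.8, 97.0; 12.0: 2.3, 93.1; 25.0: 8.9, 89.2; 48.0: 17.7, 77.3

(scatter of a reading: 1 percentage point)

* which flask leads in amount of product, in percent of the starting material charged ("all alike" within 1.5 percentage points) (Saturday's / Monday's / Thursday's / Sunday's / all alike)
* how much product is there at the end, in percent of the starting material charged: Saturday's
* how much product is there at the end, in percent of the starting material charged: Monday's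
* how much product is there at the end, in percent of the starting material charged: Thursday's
* how much product is there at the end, in percent of the starting material charged: Sunday's

**Clearing time.** Temperature comes first here, so measure its effect on the early pace directly: divide the hours of an early reading by the fraction of the charge then found as product, and you have the clearing time, the hours in which the early pace would turn the whole charge into product 90.1 h, here from the south-west run at −10 °C. The south run at 23 °C gives 13.3 h, so that step, which also raises the protic impurity from 0.034 M to 0.075 M, shortens it by a factor of 6.79, and I choose to credit this whole factor to temperature and spread it exponentially over the degrees.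

**What slows it.** The north run, with twice the charge at −10 °C and with 0.050 M of protic impurity against the south-west run's 0.034 M, reads a clearing time of 281 h, longer than the south-west run's, which I take to mean that starting material itself holds the pace back (substrate inhibition, as a reading). Accordingly the south-west run speeds up as its starting material falls, reading 54.3 h between 25.0 h and 40.0 h, shorter than at the start. The pace is not the whole end, though: the south run stops at 73.7% of product, with 0% of starting material left.

**My reckoning.** Thursday's clearing time comes to 215 h, much longer than its 30 h, so the flask stays near its early pace and you divide: 14.0% of product. Saturday's comes to 37.7 h, which gives 79.6% at the early pace and more as the pace quickens. Sunday's, reckoned beyond the warmest run, comes to 6.62 h, shorter than its time.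

**The forecast.** It puts Saturday's in the lead with 89% (78% to 96%), Monday's at 68% (50% to 78%), Thursday's at 8% (3% to 16%) and Sunday's at 68% (50% to 78%), adding “Enzyme denaturation is a risk”. My Thursday's figure stands higher than its figure.

**The result.** Saturday's leads with 90.9%, Thursday's gives 13.9%, Monday's 24.6% and Sunday's 19.5%. In Sunday's flask at 15.0 h, unfolded enzyme already stands at 97.6% of the catalyst charged and free enzyme at 0%, while product reads 19.5% then and 19.5% at 30.0 h. Put the clearing time to use backwards: Sunday's product, taken at Sunday's clearing time, amounts to 1.29 h of work at the early pace, out of the 30 h you gave it.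

    free enzyme → unfolded enzyme (k = 1.10 × 10⁻⁶ /min, Ea = 222 kJ/mol)
    starting material + free enzyme → product + free enzyme, rate k2*[starting material]*[free enzyme]/(1 + ([starting material]/Km2) + ([starting material]/Ksi2)^2) (34.0 mM, 10.0 mM, k = 6200 /M/min, Ea = 35.0 kJ/mol)
    free enzyme + product → spent catalyst (k = 0.00250 /M/min, Ea = 79.0 kJ/mol)
    starting material + protic impurity → quenched substrate (k = 0.00270 /M/min, Ea = 71.0 kJ/mol)
    (constants at 5 °C)

**Second reading.** For Thursday's flask read at 20 h, the same clearing time gives 9.30% of product, and the computed value is 9.07%.

All runs stem from a simulated flask from invented constants; noise was put on by code.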